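**Retrosynthetic overview** (ring atoms numbered as in the target: C1 carbonyl, C2=C3, C4 carbinol, C5 side-chain carbon, C6 CMe2)
1. The side chain is cut between its ketone carbon and the alkenyl carbon: Nozaki–Hiyama–Kishi coupling of ring aldehyde 21 with the Z alkenyl iodide 5, which already carries the decanoate, then oxidation.
2. The C4 carbinol comes from methyl addition to the less hindered carbonyl of ene-dione 18, anti to the C5 substituent; the aldehyde arm comes from cleavage of a butenyl group on C5.
3. The carbocycle, the only ring, is made in step 7 from acyclic diazo ketone 15: a Wolff shift makes C2–C3, a 6π-electrocyclization of the resulting dienylketene makes C1–C6, and a Claisen shift in the same pot moves the butenyl group from the oxygen on C4 to C5 and sets C5.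
4. The enabling feature: C6 is a quaternary CMe2 carbon directly on the C1 carbonyl, so the ring C1(=O)–C2=C3–C4(O)–C5–C6 is a masked 6,6-dimethylcyclohexa-2,4-dienone that cannot aromatize, and the oxygen on C4 together with the CH2 on C5 is the retron of an allyl vinyl ether.
5. Diazo ketone 15 comes from δ-lactone 9 (methyl acetoacetate plus acetone): the lactone ring fixes the enol ether geometry, a Mitsunobu reaction brings in the chirality as (R)-but-3-en-2-ol, and an E1cB ring opening releases the dienyl chain.

Key step: step 7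

Remark on the chemistry: the target is taken as the open γ-hydroxy ketone that is drawn; reversible closure to its five-membered hemiketal is assumed not to change the compound wanted.

**Step 1**
Reactants: 1 but-2-yn-1-ol
Product: 3 (2Z)-3-iodobut-2-en-1-ol, via cyclic sodium alkenylaluminate 2 (not isolated)
Conditions: NaAlH2(OCH2CH2OMe)2, THF, 0 °C to 20 °C; then I2, −78 °C to 0 °C
Reagents that add atoms: iodine, [I][I]
Why: Alkoxide-directed trans-hydroalumination of the propargylic alcohol places aluminium on C3 cis to the CH2O group in aluminate 2, and iodinolysis with retention should give the Z alkenyl iodide (hydroalumination–iodination).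

**Step 2**
Reactants: 3 (2Z)-3-iodobut-2-en-1-ol, 4 decanoyl chloride
Product: 5 (2Z)-3-iodobut-2-en-1-yl decanoate
Conditions: pyridine, DMAP (cat.), CH2Cl2, 0 °C to 20 °C
Reagents that add atoms: none
Why: Acylation of the primary allylic alcohol by the acid chloride (esterification) is fast at 0 °C and leaves the alkenyl iodide and its Z geometry untouched.

**Step 3**
Reactants: 6 methyl 3-oxobutanoate, 7 acetone
Product: 9 4-hydroxy-6,6-dimethyl-5,6-dihydro-2H-pyran-2-one, via keto ester aldol adduct 8 (not isolated)
Conditions: NaH, THF, 0 °C; n-BuLi, 0 °C; acetone, −78 °C to 0 °C; NaOH (aq.), 20 °C; HCl (aq.), pH 2, 0 °C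
Reagents that add atoms: none
Why: The acetoacetate dianion adds to acetone through its γ-carbon (dianion aldol addition), and saponification followed by acidification closes the six-membered lactone (lactonization), the usual entry to 6,6-disubstituted 4-hydroxy-5,6-dihydropyran-2-ones.

**Step 4**
Reactants: 9 4-hydroxy-6,6-dimethyl-5,6-dihydro-2H-pyran-2-one, 10 (2R)-but-3-en-2-ol
Product: 11 4-{[(2S)-but-3-en-2-yl]oxy}-6,6-dimethyl-5,6-dihydro-2H-pyran-2-one
Conditions: PPh3, DIAD, THF, 0 °C to 20 °C
Reagents that add atoms: none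
Why: The acidic vinylogous acid 9 is a competent Mitsunobu pronucleophile and should be alkylated on the C4 oxygen, with SN2 inversion at the carbinol carbon of 10 giving the S ether.

**Step 5**
Reactants: 11 4-{[(2S)-but-3-en-2-yl]oxy}-6,6-dimethyl-5,6-dihydro-2H-pyran-2-one
Product: 13 (3E)-4-{[(2S)-but-3-en-2-yl]oxy}-6-methylhepta-3,5-dien-2-one, via lithium dienoate 12 (not isolated)
Conditions: LiN(iPr)2, THF, −78 °C to 0 °C; then MeLi, 0 °C to 20 °C; inverse quench into NH4Cl (aq.)
Reagents that add atoms: methyllithium, [Li]C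
Why: Deprotonation at C5 of the dihydropyranone and expulsion of the carboxylate from C6 (vinylogous E1cB ring opening) should give dienoate 12 with the ring-enforced E enol ether geometry, and methyllithium adds to the lithium carboxylate only as far as the gem-diolate, so that work-up releases the methyl ketone (ketone synthesis from a carboxylate and an organolithium).

**Step 6**
Reactants: 13 (3E)-4-{[(2S)-but-3-en-2-yl]oxy}-6-methylhepta-3,5-dien-2-one
Product: 15 (3E)-4-{[(2S)-but-3-en-2-yl]oxy}-1-diazo-6-methylhepta-3,5-dien-2-one, via trifluoroacetyl diketone 14 (not isolated)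
Conditions: LiN(SiMe3)2, THF, −78 °C; CF3CO2CH2CF3, −78 °C; then MsN3, Et3N, H2O, MeCN, 20 °C
Reagents that add atoms: methanesulfonyl azide, CS(=O)(=O)N=[N+]=[N-]; 2,2,2-trifluoroethyl trifluoroacetate, O=C(OCC(F)(F)F)C(F)(F)F (its trifluoroacetyl group is carried only by 14)
Why: Kinetic enolization at the methyl group, trifluoroacetylation and deacylative diazo transfer from the sulfonyl azide (Regitz-type detrifluoroacetylative diazo transfer) should give the α'-diazo enone without exposing the conjugated system to diazomethane.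

**Step 7**
Reactants: 15 (3E)-4-{[(2S)-but-3-en-2-yl]oxy}-1-diazo-6-methylhepta-3,5-dien-2-one
Product: 18 (6R)-6-[(2E)-but-2-en-1-yl]-5,5-dimethylcyclohex-2-ene-1,4-dione, via dienylketene 16 (not isolated), via alkoxycyclohexadienone 17 (not isolated)
Conditions: hν (365 nm), toluene (0.01 M, degassed), 20 °C; then dark, 110 °C
Reagents that add atoms: none
Why: Light expels N2 and the alkoxydienyl group shifts from the carbonyl carbon to the diazo carbon (Wolff rearrangement), which makes the bond between the future alkene carbons C2 and C3 of the target ring and gives dienylketene 16. The ketene carbon of 16 then bonds to the dimethyl-substituted diene terminus in a thermally allowed disrotatory 6π-electrocyclization (bond C1–C6), the only ring closure, giving cyclohexa-2,4-dienone 17; at 110 °C the allyl dienyl ether of 17 undergoes a [3,3]-sigmatropic Claisen rearrangement that moves the butenyl group from the oxygen on C4 to C5 and leaves the ene-dione. The closest known reactions are the photochemical Wolff rearrangement of α'-diazo enones to vinylketenes, the thermal closure of dienylketenes to 6,6-disubstituted cyclohexa-2,4-dienones and the aliphatic Claisen rearrangement with 1,3-chirality transfer. The one new stereocentre (C6 of 18, C5 of the target) is controlled by the S carbinol carbon of the ether through a chair transition state with its methyl group equatorial, which should give the R configuration and an E alkene. The step needs the Wolff shift to win over carbene addition to the nearby alkene (metal-free photolysis, electron-rich migrating alkenyl group), a cis arrangement of the ketene and dimethylvinyl groups on the central double bond (the E enol ether geometry fixed by lactone 11), and ring closure without aromatization or dimerization (the quaternary terminus carries no hydrogen; the solution is kept at 0.01 M).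

**Step 8**
Reactants: 18 (6R)-6-[(2E)-but-2-en-1-yl]-5,5-dimethylcyclohex-2-ene-1,4-dione
Product: 19 (4S,5R)-5-[(2E)-but-2-en-1-yl]-4-hydroxy-4,6,6-trimethylcyclohex-2-en-1-one
Conditions: MeLi, CeCl3, THF, −78 °C
Reagents that add atoms: methyllithium, [Li]C
Why: The organocerium reagent MeCeCl2 adds 1,2 and without enolization (organocerium carbonyl addition) to the C1 carbonyl of 18, which is flanked by a CH, in preference to the C4 carbonyl next to the quaternary carbon, and it should approach anti to the butenyl group on C6, so that the new hydroxyl group is cis to the side chain (4S in 19).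

**Step 9**
Reactants: 19 (4S,5R)-5-[(2E)-but-2-en-1-yl]-4-hydroxy-4,6,6-trimethylcyclohex-2-en-1-one
Product: 20 (4S,5R)-5-[(2E)-but-2-en-1-yl]-4,6,6-trimethyl-4-[(triethylsilyl)oxy]cyclohex-2-en-1-one
Conditions: Et3SiOTf, 2,6-lutidine, CH2Cl2, −78 °C to 0 °C
Reagents that add atoms: triethylsilyl trifluoromethanesulfonate, CC[Si](CC)(CC)OS(=O)(=O)C(F)(F)F
Why: Silyl ether formation with a silyl triflate and a hindered pyridine base protects the tertiary alcohol, which would otherwise close onto the aldehyde of step 10 as a lactol; the remaining ketone has no α-hydrogen and cannot form a silyl enol ether.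

**Step 10**
Reactants: 20 (4S,5R)-5-[(2E)-but-2-en-1-yl]-4,6,6-trimethyl-4-[(triethylsilyl)oxy]cyclohex-2-en-1-one
Product: 21 2-[(1R,2S)-2,6,6-trimethyl-5-oxo-2-[(triethylsilyl)oxy]cyclohex-3-en-1-yl]acetaldehyde
Conditions: OsO4 (cat.), NaIO4, 2,6-lutidine, 1,4-dioxane/H2O, 20 °C
Reagents that add atoms: osmium tetroxide, O=[Os](=O)(=O)=O (delivers the aldehyde oxygen); sodium periodate, [Na+].[O-]I(=O)(=O)=O (regenerates it and cleaves the diol)
Why: Dihydroxylation and periodate cleavage (Lemieux–Johnson oxidation) should attack the electron-rich disubstituted butenyl alkene much faster than the electron-poor ring enone and release the aldehyde with loss of acetaldehyde.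

**Step 11**
Reactants: 21 2-[(1R,2S)-2,6,6-trimethyl-5-oxo-2-[(triethylsilyl)oxy]cyclohex-3-en-1-yl]acetaldehyde, 5 (2Z)-3-iodobut-2-en-1-yl decanoate
Product: 22 (2Z)-4-hydroxy-3-methyl-5-[(1R,2S)-2,6,6-trimethyl-5-oxo-2-[(triethylsilyl)oxy]cyclohex-3-en-1-yl]pent-2-en-1-yl decanoate (both C4 epimers)
Conditions: CrCl2, NiCl2 (cat.), DMSO, 20 °C
Reagents that add atoms: none
Why: In the Nozaki–Hiyama–Kishi coupling zerovalent nickel inserts into the C–I bond and passes the alkenyl group to trivalent chromium, which adds only to the aldehyde, so that the ester, the enone and the silyl ether should survive and the Z geometry be retained; the new carbinol centre is not controlled and is removed in step 12.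

**Step 12**
Reactants: 22 (2Z)-4-hydroxy-3-methyl-5-[(1R,2S)-2,6,6-trimethyl-5-oxo-2-[(triethylsilyl)oxy]cyclohex-3-en-1-yl]pent-2-en-1-yl decanoate
Product: 23 (2Z)-3-methyl-4-oxo-5-[(1R,2S)-2,6,6-trimethyl-5-oxo-2-[(triethylsilyl)oxy]cyclohex-3-en-1-yl]pent-2-en-1-yl decanoate
Conditions: Dess–Martin periodinane, NaHCO3, CH2Cl2, 0 °C to 20 °C
Reagents that add atoms: none
Why: Dess–Martin oxidation of the secondary allylic alcohol under buffered conditions should give the Z enone without isomerization and leave the ester and the silyl ether intact.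

**Step 13**
Reactants: 23 (2Z)-3-methyl-4-oxo-5-[(1R,2S)-2,6,6-trimethyl-5-oxo-2-[(triethylsilyl)oxy]cyclohex-3-en-1-yl]pent-2-en-1-yl decanoate
Product: 24 (2Z)-5-[(1R,2S)-2-hydroxy-2,6,6-trimethyl-5-oxocyclohex-3-en-1-yl]-3-methyl-4-oxopent-2-en-1-yl decanoate
Conditions: HF·pyridine, pyridine, THF, 0 °C
Reagents that add atoms: none
Why: Fluoride-mediated desilylation under buffered conditions should cleave the tertiary silyl ether without touching the ester or isomerizing the Z enone.

**Compound list**
1 | but-2-yn-1-ol | CC#CCO | starting material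
2 | sodium 2,2-bis(2-methoxyethoxy)-3-methyl-2,5-dihydro-1,2-oxaluminol-2-uide (cyclic alkenylaluminate, Al on C3 cis to CH2O) | CC1=CCO[Al-]1(OCCOC)OCCOC.[Na+] | intermediate
3 | (2Z)-3-iodobut-2-en-1-ol | OC/C=C(/C)I | intermediate
4 | decanoyl chloride | CCCCCCCCCC(=O)Cl | starting material
5 | (2Z)-3-iodobut-2-en-1-yl decanoate | CCCCCCCCCC(=O)OC/C=C(/C)I | intermediate
6 | methyl 3-oxobutanoate | COC(=O)CC(C)=O | starting material
7 | acetone | CC(C)=O | starting material
8 | methyl 5-hydroxy-5-methyl-3-oxohexanoate | COC(=O)CC(=O)CC(C)(C)O | intermediate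
9 | 4-hydroxy-6,6-dimethyl-5,6-dihydro-2H-pyran-2-one | OC1=CC(=O)OC(C)(C)C1 | intermediate
10 | (2R)-but-3-en-2-ol | C=C[C@@H](C)O | starting material
11 | 4-{[(2S)-but-3-en-2-yl]oxy}-6,6-dimethyl-5,6-dihydro-2H-pyran-2-one | C=C[C@H](C)OC1=CC(=O)OC(C)(C)C1 | intermediate
12 | lithium (2E)-3-{[(2S)-but-3-en-2-yl]oxy}-5-methylhexa-2,4-dienoate | [Li+].[O-]C(=O)/C=C(/O[C@@H](C)C=C)C=C(C)C | intermediate
13 | (3E)-4-{[(2S)-but-3-en-2-yl]oxy}-6-methylhepta-3,5-dien-2-one | CC(=O)/C=C(/O[C@@H](C)C=C)C=C(C)C | intermediate
14 | (5E)-6-{[(2S)-but-3-en-2-yl]oxy}-1,1,1-trifluoro-8-methylnona-5,7-diene-2,4-dione | O=C(CC(=O)/C=C(/O[C@@H](C)C=C)C=C(C)C)C(F)(F)F | intermediate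
15 | (3E)-4-{[(2S)-but-3-en-2-yl]oxy}-1-diazo-6-methylhepta-3,5-dien-2-one | [N-]=[N+]=CC(=O)/C=C(/O[C@@H](C)C=C)C=C(C)C | intermediate
16 | (3E)-4-{[(2S)-but-3-en-2-yl]oxy}-6-methylhepta-1,3,5-trien-1-one | O=C=C/C=C(/O[C@@H](C)C=C)C=C(C)C | intermediate
17 | 4-{[(2S)-but-3-en-2-yl]oxy}-6,6-dimethylcyclohexa-2,4-dien-1-one | C=C[C@H](C)OC1=CC(C)(C)C(=O)C=C1 | intermediate
18 | (6R)-6-[(2E)-but-2-en-1-yl]-5,5-dimethylcyclohex-2-ene-1,4-dione | C/C=C/C[C@@H]1C(C)(C)C(=O)C=CC1=O | intermediate
19 | (4S,5R)-5-[(2E)-but-2-en-1-yl]-4-hydroxy-4,6,6-trimethylcyclohex-2-en-1-one | C/C=C/C[C@@H]1C(C)(C)C(=O)C=C[C@]1(C)O | intermediate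
20 | (4S,5R)-5-[(2E)-but-2-en-1-yl]-4,6,6-trimethyl-4-[(triethylsilyl)oxy]cyclohex-2-en-1-one | C/C=C/C[C@@H]1C(C)(C)C(=O)C=C[C@]1(C)O[Si](CC)(CC)CC | intermediate
21 | 2-[(1R,2S)-2,6,6-trimethyl-5-oxo-2-[(triethylsilyl)oxy]cyclohex-3-en-1-yl]acetaldehyde | O=CC[C@@H]1C(C)(C)C(=O)C=C[C@]1(C)O[Si](CC)(CC)CC | intermediate
22 | (2Z)-4-hydroxy-3-methyl-5-[(1R,2S)-2,6,6-trimethyl-5-oxo-2-[(triethylsilyl)oxy]cyclohex-3-en-1-yl]pent-2-en-1-yl decanoate (both C4 epimers) | CCCCCCCCCC(=O)OC/C=C(/C)C(O)C[C@@H]1C(C)(C)C(=O)C=C[C@]1(C)O[Si](CC)(CC)CC | intermediate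
23 | (2Z)-3-methyl-4-oxo-5-[(1R,2S)-2,6,6-trimethyl-5-oxo-2-[(triethylsilyl)oxy]cyclohex-3-en-1-yl]pent-2-en-1-yl decanoate | CCCCCCCCCC(=O)OC/C=C(/C)C(=O)C[C@@H]1C(C)(C)C(=O)C=C[C@]1(C)O[Si](CC)(CC)CC | intermediate
24 | (2Z)-5-[(1R,2S)-2-hydroxy-2,6,6-trimethyl-5-oxocyclohex-3-en-1-yl]-3-methyl-4-oxopent-2-en-1-yl decanoate | CCCCCCCCCC(=O)OC/C=C(/C)C(=O)C[C@@H]1C(C)(C)C(=O)C=C[C@]1(C)O | target

**Step count**
Total: 13 steps. Longest linear sequence: 11 steps (steps 3 to 13); steps 1 and 2 make the side-chain fragment.

**Steps most likely to fail**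

Step 7. Bimolecular [4+2] dimerization of dienone 17 may outrun the Claisen shift at the temperature it needs, a boat transition state may leak and lower the enantiopurity, and photoisomerization of the enol ether double bond may divert part of the ketene. The fallback sets out from 17 and comes back at 21; it replaces chirality transfer by catalyst control. The operation is stopped after the photochemical stage and 17 is hydrolysed (HCl 1 M, THF, 20 °C) to 5,5-dimethylcyclohex-2-ene-1,4-dione F1. Its sodium enolate (NaN(SiMe3)2, THF, −78 °C) is trapped on oxygen with allyl chloroformate to give 3,3-dimethyl-4-oxocyclohexa-1,5-dien-1-yl prop-2-en-1-yl carbonate F2. Decarboxylative asymmetric allylic alkylation (Pd2(dba)3, trans-N,N'-bis[2-(diphenylphosphino)benzoyl]cyclohexane-1,2-diamine, 1,4-dioxane, 20 °C; the ligand antipode is chosen in a test run for the 6R sense) should give (6R)-5,5-dimethyl-6-(prop-2-en-1-yl)cyclohex-2-ene-1,4-dione F3. Methyl addition as in step 8 gives (4S,5R)-4-hydroxy-4,6,6-trimethyl-5-(prop-2-en-1-yl)cyclohex-2-en-1-one F4, silylation as in step 9 gives (4S,5R)-4,6,6-trimethyl-5-(prop-2-en-1-yl)-4-[(triethylsilyl)oxy]cyclohex-2-en-1-one F5, and Lemieux–Johnson cleavage as in step 10 gives 21.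

Step 8. The reagent may attack the C4 carbonyl of 18 next to the quaternary carbon, or approach the C1 carbonyl from the butenyl face and give the C4 epimer of 19. The fallback sets out from 18 and comes back at 19; it delivers the carbon as a methylene from a sulfur ylide, which adds irreversibly and with the facial preference opposite to that of organolithium-type reagents. Dimethylsulfonium methylide (Me3S+ I−, KN(SiMe3)2, THF, −10 °C; Corey–Chaykovsky epoxidation) should give (3S,8R)-8-[(2E)-but-2-en-1-yl]-7,7-dimethyl-1-oxaspiro[2.5]oct-4-en-6-one F6, with the epoxide oxygen cis to the butenyl group. LiAlH4 (THF, 0 °C) opens the epoxide at its CH2 carbon and reduces the ring ketone to give (1S,6R)-6-[(2E)-but-2-en-1-yl]-1,5,5-trimethylcyclohex-2-ene-1,4-diol F7 (both C4 epimers). MnO2 (CH2Cl2, 20 °C) reoxidizes only the secondary allylic alcohol to give 19.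

Step 4. SN2′ capture or ionization of the allylic oxyphosphonium ion may give the regioisomeric but-2-enyl ether or a partly racemized ether 11, and every later stereocentre depends on its purity. The fallback sets out from 9 and comes back at 11; it forms the vinylic C–O bond instead of the allylic one. Acid 9 is condensed with (2S)-but-3-en-2-ol (C=C[C@H](C)O; camphorsulfonic acid cat., toluene, 4 Å molecular sieves, 60 °C; vinylogous esterification), in which the carbinol C–O bond is not broken and the configuration is retained. This fallback makes no new compound (F0).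

**Further compounds**
F1 | step 7 | 5,5-dimethylcyclohex-2-ene-1,4-dione | CC1(C)CC(=O)C=CC1=O
F2 | step 7 | 3,3-dimethyl-4-oxocyclohexa-1,5-dien-1-yl prop-2-en-1-yl carbonate | C=CCOC(=O)OC1=CC(C)(C)C(=O)C=C1
F3 | step 7 | (6R)-5,5-dimethyl-6-(prop-2-en-1-yl)cyclohex-2-ene-1,4-dione | C=CC[C@@H]1C(C)(C)C(=O)C=CC1=O
F4 | step 7 | (4S,5R)-4-hydroxy-4,6,6-trimethyl-5-(prop-2-en-1-yl)cyclohex-2-en-1-one | C=CC[C@@H]1C(C)(C)C(=O)C=C[C@]1(C)O
F5 | step 7 | (4S,5R)-4,6,6-trimethyl-5-(prop-2-en-1-yl)-4-[(triethylsilyl)oxy]cyclohex-2-en-1-one | C=CC[C@@H]1C(C)(C)C(=O)C=C[C@]1(C)O[Si](CC)(CC)CC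
F6 | step 8 | (3S,8R)-8-[(2E)-but-2-en-1-yl]-7,7-dimethyl-1-oxaspiro[2.5]oct-4-en-6-one | C/C=C/C[C@@H]1C(C)(C)C(=O)C=C[C@@]12CO2
F7 | step 8 | (1S,6R)-6-[(2E)-but-2-en-1-yl]-1,5,5-trimethylcyclohex-2-ene-1,4-diol (both C4 epimers) | C/C=C/C[C@@H]1C(C)(C)C(O)C=C[C@]1(C)O
F0 | step 4 | none | none
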